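**Plan**

- Retrosynthesis: the stilbene is cut at the C5–vinyl bond (Heck: aryl bromide 12 + styrene 15). The C3–CH2OH group is traced back to a C3 methyl ester (11). The C3–C3a bond of the dihydrofuran is then cut and the arene carbon returned to the ester carbon, which gives flavanone 8. Compound 8 is cut at C2–aryl into chromone 4 and boronic acid 7.
- Enabling feature: in the ring O1–C2–C3–C3a–C7a, C3 carries the arene carbon C3a and an exocyclic one-carbon group next to the O-benzylic C2. This is the pattern left when C4a of a chroman-4-one ring O1–C2–C3–C4(=O)–C4a–C8a shifts from C4 to C3 and C4 leaves the ring as an ester.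
- Forward order: ring A with its bromine handle and the pyranone ring (chromone 4) come first. Asymmetric arylation at C2 gives the six-membered flavanone ring, and an oxidative 1,2-aryl shift contracts it to the dihydrofuran ring. Reduction, Heck coupling and desilylation finish the chain.
- Stereochemistry: C2 comes from the catalyst-controlled conjugate addition (step 5). C3 is relayed from C2 in the ring contraction (iodine enters anti, migration inverts C3, trans product). The E-alkene comes from the Heck reaction.
- Helpers: the pivalate on the syringyl oxygen shields that ring in the acid/oxidant step and falls to the hydride of step 7. The TBS groups on the resorcinol oxygens fall last.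

Key step: step 6

Remark: (S)-t-BuPyOx is assumed to give the (2R)-flavanone, by carrying its facial preference with β-substituted cyclic enones over to C2 of the chromone; if the opposite sense is found, the (R)-ligand is used.

**Route**

Step 1
Reactants: 1 2'-hydroxy-3'-methoxyacetophenone
Product: 2 1-(5-bromo-2-hydroxy-3-methoxyphenyl)ethan-1-one
Conditions: NBS (1.05 equiv), MeCN, 0 °C to rt
Reagents that add atoms: N-bromosuccinimide, O=C1CCC(=O)N1Br
Why: Electrophilic aromatic bromination goes para to the phenol OH (meta to the acetyl group), the only strongly activated free position, since both positions ortho to the OH are occupied.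

Step 2
Reactants: 2 1-(5-bromo-2-hydroxy-3-methoxyphenyl)ethan-1-one
Product: 4 6-bromo-8-methoxy-4H-chromen-4-one, via enaminone 3 (not isolated)
Conditions: Me2NCH(OMe)2 (1.5 equiv), toluene, 110 °C; concentrate; conc. HCl, CH2Cl2, 40 °C
Reagents that add atoms: N,N-dimethylformamide dimethyl acetal, COC(OC)N(C)C
Why: Standard chromone annulation: condensation of the methyl ketone with the amide acetal gives the enaminone, and acid promotes intramolecular O-conjugate addition with loss of dimethylamine.

Step 3
Reactants: 5 4-bromo-2,6-dimethoxyphenol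
Product: 6 4-bromo-2,6-dimethoxyphenyl pivalate
Conditions: PivCl (1.2 equiv), Et3N, DMAP (cat.), CH2Cl2, 0 °C to rt
Reagents that add atoms: pivaloyl chloride, CC(C)(C)C(=O)Cl
Why: O-acylation of the phenol gives an acid-stable, electron-withdrawing ester that should later protect this ring from the oxidant and from benzylic ionisation.

Step 4
Reactants: 6 4-bromo-2,6-dimethoxyphenyl pivalate
Product: 7 [3,5-dimethoxy-4-(pivaloyloxy)phenyl]boronic acid
Conditions: B2(OH)4 (3 equiv), chloro(2-dicyclohexylphosphino-2',4',6'-triisopropylbiphenyl)[2-(2'-aminobiphenyl)]palladium (second-generation XPhos palladacycle, 1 mol %), XPhos (2 mol %), KOAc (3 equiv), EtOH, 80 °C; aqueous work-up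
Reagents that add atoms: tetrahydroxydiboron, OB(O)B(O)O
Why: Palladium-catalysed Miyaura-type borylation of the aryl bromide with tetrahydroxydiboron gives the free boronic acid directly, and the weak base KOAc should leave the hindered pivalate intact.

Step 5
Reactants: 4 6-bromo-8-methoxy-4H-chromen-4-one; 7 [3,5-dimethoxy-4-(pivaloyloxy)phenyl]boronic acid (2 equiv)
Product: 8 (2R)-6-bromo-2-[3,5-dimethoxy-4-(pivaloyloxy)phenyl]-8-methoxychroman-4-one
Conditions: Pd(OCOCF3)2 (5 mol %), (S)-4-tert-butyl-2-(pyridin-2-yl)-4,5-dihydrooxazole [(S)-t-BuPyOx, 6 mol %], NH4PF6 (30 mol %), H2O (5 equiv), ClCH2CH2Cl, 60 °C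
Reagents that add atoms: none
Why: Palladium-catalysed asymmetric conjugate addition of an arylboronic acid to a chromone: transmetalation, enantio-determining insertion of C2=C3 into the aryl–palladium bond with one face blocked by the tert-butyl group of the ligand (C2 set as R), and protonolysis of the palladium enolate, a cycle that stays at divalent palladium and so should not touch the C–Br bond.

Step 6
Reactants: 8 (2R)-6-bromo-2-[3,5-dimethoxy-4-(pivaloyloxy)phenyl]-8-methoxychroman-4-one
Product: 11 methyl (2R,3R)-5-bromo-2-[3,5-dimethoxy-4-(pivaloyloxy)phenyl]-7-methoxy-2,3-dihydro-1-benzofuran-3-carboxylate, via enol ether 9 (not isolated), via iodane 10 (not isolated)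
Conditions: PhI(OAc)2 (1.3 equiv), conc. H2SO4, HC(OMe)3, rt; aqueous NaHCO3 work-up
Reagents that add atoms: trimethyl orthoformate, COC(OC)OC; water, O
Why: Acid and orthoformate turn the C4 ketone into its dimethyl ketal and the enol ether 9, which the trivalent iodine electrophile attacks at C3 on the face away from the C2 aryl group while methanol returns to C4, giving the 2,3-trans iodanyl ketal 10; the C4–C4a bond, antiperiplanar to the equatorial C3–I bond, then shifts to C3 as iodobenzene leaves, and the dimethoxycarbenium ion left at the former C4 is hydrolysed to the methyl ester on work-up. The closest known reaction type is the oxidative ring contraction of flavanones to methyl trans-2-aryl-2,3-dihydrobenzofuran-3-carboxylates by PhI(OAc)2 or Tl(NO3)3 in trimethyl orthoformate, a semipinacol-type 1,2-aryl shift. The five-membered ring O1–C2–C3–C3a–C7a is closed not by a cyclisation but by this 1,2-shift of the arene carbon through a bridged, phenonium-like (3-exo) transition state, the six-membered pyranone ring giving up C4 to the exocyclic position. C2 is not touched and keeps the R configuration of 8; C3 is controlled by C2, since iodine enters anti to the aryl group and the migration inverts C3, which places the ester trans to the aryl group (2R,3R), the arrangement that is also thermodynamically preferred. The step needs C4a migration in preference to migration of the C2 aryl group (isoflavone), to elimination (flavone), to oxidation of the arenes and to ionisation of the C2–O bond; the two ketal oxygens at C4 and the ortho oxygen O1 on the migrating ring drive the wanted shift, and the pivalate makes the C2 aryl ring a poor migrating group, a poor substrate for the oxidant and a poor stabiliser of a C2 cation.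

Step 7
Reactants: 11 methyl (2R,3R)-5-bromo-2-[3,5-dimethoxy-4-(pivaloyloxy)phenyl]-7-methoxy-2,3-dihydro-1-benzofuran-3-carboxylate
Product: 12 4-[(2R,3S)-5-bromo-3-(hydroxymethyl)-7-methoxy-2,3-dihydro-1-benzofuran-2-yl]-2,6-dimethoxyphenol
Conditions: i-Bu2AlH (5 equiv), CH2Cl2, −78 to 0 °C; aqueous potassium sodium tartrate work-up
Reagents that add atoms: none
Why: Aluminium hydride reduction takes the methyl ester to the primary alcohol and cleaves the aryl pivalate in the same operation; the non-basic reagent should neither enolise C3 nor open the C2–O bond, no stereocentre is formed, and the C3 descriptor changes from R to S only through the change in substituent priorities.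

Step 8
Reactants: 13 3,5-dihydroxybenzaldehyde
Product: 14 3,5-bis[(tert-butyldimethylsilyl)oxy]benzaldehyde
Conditions: TBSCl (2.4 equiv), imidazole (5 equiv), DMF, rt
Reagents that add atoms: tert-butyldimethylsilyl chloride, CC(C)(C)[Si](C)(C)Cl
Why: Imidazole-promoted silylation of both phenols gives ethers that tolerate ylide and palladium chemistry and fall to fluoride at the end.

Step 9
Reactants: 14 3,5-bis[(tert-butyldimethylsilyl)oxy]benzaldehyde
Product: 15 3,5-bis[(tert-butyldimethylsilyl)oxy]styrene
Conditions: Ph3PCH3Br (1.3 equiv), n-BuLi (1.25 equiv), THF, 0 °C; then 14, 0 °C to rt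
Reagents that add atoms: methyltriphenylphosphonium bromide, C[P+](c1ccccc1)(c1ccccc1)c1ccccc1.[Br-]
Why: Wittig methylenation of the aryl aldehyde with the non-stabilised ylide, formed before the aldehyde is added so that no free base meets the silyl ethers.

Step 10
Reactants: 12 4-[(2R,3S)-5-bromo-3-(hydroxymethyl)-7-methoxy-2,3-dihydro-1-benzofuran-2-yl]-2,6-dimethoxyphenol; 15 3,5-bis[(tert-butyldimethylsilyl)oxy]styrene (1.5 equiv)
Product: 16 4-[(2R,3S)-5-{(E)-2-[3,5-bis(tert-butyldimethylsilyloxy)phenyl]ethenyl}-3-(hydroxymethyl)-7-methoxy-2,3-dihydro-1-benzofuran-2-yl]-2,6-dimethoxyphenol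
Conditions: Pd2(dba)3 (2.5 mol %), [HP(t-Bu)3]BF4 (10 mol %), Cy2NMe (2.5 equiv), 1,4-dioxane, 80 °C
Reagents that add atoms: none
Why: Heck reaction: oxidative addition of the electron-rich aryl bromide to zerovalent palladium bearing P(t-Bu)3, syn-insertion of the styrene at its terminal carbon and syn-β-hydride elimination should give the (E)-stilbene, and the mild amine base leaves the silyl ethers, the free OH groups and both stereocentres alone.

Step 11
Reactants: 16 the bis-silyl stilbene of step 10
Product: 17 Gnetucleistol F, 5-[(E)-2-[(2R,3S)-2-(4-hydroxy-3,5-dimethoxyphenyl)-3-(hydroxymethyl)-7-methoxy-2,3-dihydro-1-benzofuran-5-yl]ethenyl]benzene-1,3-diol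
Conditions: Bu4NF (2.5 equiv), AcOH (2.5 equiv), THF, 0 °C
Reagents that add atoms: none
Why: Fluoride cleavage of the two aryl silyl ethers; buffering with acetic acid keeps the phenols protonated, so the p-hydroxybenzylic C2–O bond should not ionise and the polyphenolic stilbene is not exposed to strong base.

**Compound list**

1 | 2'-hydroxy-3'-methoxyacetophenone | CC(=O)c1cccc(OC)c1O | starting material
2 | 1-(5-bromo-2-hydroxy-3-methoxyphenyl)ethan-1-one | CC(=O)c1cc(Br)cc(OC)c1O | intermediate
3 | (E)-1-(5-bromo-2-hydroxy-3-methoxyphenyl)-3-(dimethylamino)prop-2-en-1-one | CN(C)/C=C/C(=O)c1cc(Br)cc(OC)c1O | intermediate (not isolated)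
4 | 6-bromo-8-methoxy-4H-chromen-4-one | COc1cc(Br)cc2c(=O)ccoc12 | intermediate
5 | 4-bromo-2,6-dimethoxyphenol | COc1cc(Br)cc(OC)c1O | starting material
6 | 4-bromo-2,6-dimethoxyphenyl pivalate | COc1cc(Br)cc(OC)c1OC(=O)C(C)(C)C | intermediate
7 | [3,5-dimethoxy-4-(pivaloyloxy)phenyl]boronic acid | COc1cc(B(O)O)cc(OC)c1OC(=O)C(C)(C)C | intermediate
8 | (2R)-6-bromo-2-[3,5-dimethoxy-4-(pivaloyloxy)phenyl]-8-methoxychroman-4-one | COc1cc(Br)cc2c1O[C@@H](c1cc(OC)c(OC(=O)C(C)(C)C)c(OC)c1)CC2=O | intermediate
9 | (2R)-6-bromo-2-[3,5-dimethoxy-4-(pivaloyloxy)phenyl]-4,8-dimethoxy-2H-chromene (enol ether) | COc1cc(Br)cc2c1O[C@@H](c1cc(OC)c(OC(=O)C(C)(C)C)c(OC)c1)C=C2OC | intermediate (not isolated)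
10 | (2S,3S)-3-[acetoxy(phenyl)-λ3-iodanyl]-6-bromo-2-[3,5-dimethoxy-4-(pivaloyloxy)phenyl]-4,4,8-trimethoxychromane (iodine trans to the C2 aryl group; C2 spatially as in 8) | COc1cc(Br)cc2c1O[C@@H](c1cc(OC)c(OC(=O)C(C)(C)C)c(OC)c1)[C@H](I(OC(C)=O)c1ccccc1)C2(OC)OC | intermediate (not isolated)
11 | methyl (2R,3R)-5-bromo-2-[3,5-dimethoxy-4-(pivaloyloxy)phenyl]-7-methoxy-2,3-dihydro-1-benzofuran-3-carboxylate (2,3-trans) | COc1cc([C@@H]2Oc3c(OC)cc(Br)cc3[C@H]2C(=O)OC)cc(OC)c1OC(=O)C(C)(C)C | intermediate
12 | 4-[(2R,3S)-5-bromo-3-(hydroxymethyl)-7-methoxy-2,3-dihydro-1-benzofuran-2-yl]-2,6-dimethoxyphenol (2,3-trans) | COc1cc([C@@H]2Oc3c(OC)cc(Br)cc3[C@H]2CO)cc(OC)c1O | intermediate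
13 | 3,5-dihydroxybenzaldehyde | O=Cc1cc(O)cc(O)c1 | starting material
14 | 3,5-bis[(tert-butyldimethylsilyl)oxy]benzaldehyde | O=Cc1cc(O[Si](C)(C)C(C)(C)C)cc(O[Si](C)(C)C(C)(C)C)c1 | intermediate
15 | 3,5-bis[(tert-butyldimethylsilyl)oxy]styrene | C=Cc1cc(O[Si](C)(C)C(C)(C)C)cc(O[Si](C)(C)C(C)(C)C)c1 | intermediate
16 | 4-[(2R,3S)-5-{(E)-2-[3,5-bis(tert-butyldimethylsilyloxy)phenyl]ethenyl}-3-(hydroxymethyl)-7-methoxy-2,3-dihydro-1-benzofuran-2-yl]-2,6-dimethoxyphenol | COc1cc([C@@H]2Oc3c(OC)cc(/C=C/c4cc(O[Si](C)(C)C(C)(C)C)cc(O[Si](C)(C)C(C)(C)C)c4)cc3[C@H]2CO)cc(OC)c1O | intermediate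
17 | Gnetucleistol F, (2R,3S), E | COc1cc([C@@H]2Oc3c(OC)cc(/C=C/c4cc(O)cc(O)c4)cc3[C@H]2CO)cc(OC)c1O | target

**Count**

Total step count: 11.
Longest linear sequence: 7 steps (steps 1, 2, 5, 6, 7, 10, 11, from compound 1).

**Steps most likely to fail, with fallbacks**

Step 6. The iodane may collapse by elimination toward the flavone or by migration of the C2 aryl group. The oxidant may attack the methoxyarenes, or the strong acid may ionise the C2–O bond and erode the enantiopurity.
The fallback keeps the ring contraction but runs it as a Wolff rearrangement. It sets out from 8. Trifluoroacetylation of the lithium enolate (LiN(SiMe3)2, CF3CO2CH2CF3, THF, −78 °C, kept cold to avoid ring opening of the enolate) should give the α-trifluoroacetyl ketone F1. Detrifluoroacetylative diazo transfer (MsN3, Et3N, H2O, MeCN, rt) should give the α-diazo ketone F2. Irradiation in MeOH (Pyrex-filtered mercury lamp, 0 °C) expels nitrogen while C4a shifts from C4 to C3, giving the ring-contracted ketene F3. Methanol traps it as 11 together with its C3 epimer, the cis ester F4. DBU in toluene at rt should equilibrate F4 to the trans ester, and the sequence comes back to the route at 11.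

Step 5. Insertion of the electron-rich chromone may be slow, the boronic acid may protodeboronate, or the facial selectivity may be insufficient.
The fallback replaces catalyst control by a kinetic resolution and sets out from 4 and 7. With achiral 2,2'-bipyridine in place of the chiral ligand (Pd(OCOCF3)2, 2,2'-bipyridine, H2O, ClCH2CH2Cl, 60 °C) the more active catalyst should give the racemic flavanone F5. Asymmetric transfer hydrogenation (RuCl(p-cymene)[(S,S)-TsDPEN], HCO2H/Et3N, EtOAc, rt, stopped near half conversion) is expected to reduce the (2S)-ketone faster, to the cis flavan-4-ol F6. The unreacted (2R)-ketone is separated by chromatography, and the route is rejoined at 8.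

Step 10. The aryl silyl ethers may be lost at 80 °C in the presence of ammonium bromide, the free phenol may inhibit the catalyst, or insertion may occur at the internal alkene carbon.
The fallback forms the alkene by metathesis and sets out from 12. Stille coupling with tributyl(vinyl)stannane (Pd(PPh3)4, toluene, 100 °C, neutral conditions) should give the 5-vinyl compound F7. Cross-metathesis of F7 with an excess of 15 (second-generation Grubbs catalyst RuCl2(H2IMes)(PCy3)(=CHPh), CH2Cl2, 40 °C) should give the (E)-stilbene, and the route is rejoined at 16.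

**Further compounds**

F1 | step 6 | (2S)-6-bromo-2-[3,5-dimethoxy-4-(pivaloyloxy)phenyl]-4-hydroxy-8-methoxy-3-(trifluoroacetyl)-2H-chromene (enol form of the α-trifluoroacetyl ketone; C2 spatially as in 8) | COc1cc(Br)cc2c1O[C@@H](c1cc(OC)c(OC(=O)C(C)(C)C)c(OC)c1)C(C(=O)C(F)(F)F)=C2O
F2 | step 6 | (2S)-6-bromo-3-diazo-2-[3,5-dimethoxy-4-(pivaloyloxy)phenyl]-8-methoxychroman-4-one (C2 spatially as in 8) | COc1cc(Br)cc2c1O[C@@H](c1cc(OC)c(OC(=O)C(C)(C)C)c(OC)c1)C(=[N+]=[N-])C2=O
F3 | step 6 | (2S)-5-bromo-2-[3,5-dimethoxy-4-(pivaloyloxy)phenyl]-7-methoxy-3-(oxomethylidene)-2,3-dihydro-1-benzofuran (ketene) | COc1cc([C@@H]2Oc3c(OC)cc(Br)cc3C2=C=O)cc(OC)c1OC(=O)C(C)(C)C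
F4 | step 6 | methyl (2R,3S)-5-bromo-2-[3,5-dimethoxy-4-(pivaloyloxy)phenyl]-7-methoxy-2,3-dihydro-1-benzofuran-3-carboxylate (2,3-cis, C3 epimer of 11) | COc1cc([C@@H]2Oc3c(OC)cc(Br)cc3[C@@H]2C(=O)OC)cc(OC)c1OC(=O)C(C)(C)C
F5 | step 5 | racemic 6-bromo-2-[3,5-dimethoxy-4-(pivaloyloxy)phenyl]-8-methoxychroman-4-one | COc1cc(Br)cc2c1OC(c1cc(OC)c(OC(=O)C(C)(C)C)c(OC)c1)CC2=O
F6 | step 5 | (2S,4S)-6-bromo-2-[3,5-dimethoxy-4-(pivaloyloxy)phenyl]-8-methoxychroman-4-ol (2,4-cis) | COc1cc(Br)cc2c1O[C@H](c1cc(OC)c(OC(=O)C(C)(C)C)c(OC)c1)C[C@@H]2O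
F7 | step 10 | 4-[(2R,3S)-5-ethenyl-3-(hydroxymethyl)-7-methoxy-2,3-dihydro-1-benzofuran-2-yl]-2,6-dimethoxyphenol | COc1cc([C@@H]2Oc3c(OC)cc(C=C)cc3[C@H]2CO)cc(OC)c1O
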